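**Retrosynthetic overview**

1. The last step removes five silyl ethers from 33. Before it, one transform cuts two bonds of 33 at once: the lactone bond C4–C5 (ring closure) and the exocyclic CH2–aryl bond to ring B. This leads back to the halomethyl (2R)-2-(arylmethyl)but-3-enoate 21/32 and aryl iodide 31 (5-exo radical cyclization relayed into a nickel aryl coupling).
2. Enabling feature: in the γ-butyrolactone (ring L: O1, C2(=O), C3, C4, C5), C5 is an unsubstituted O–CH2 bound only to O1 and C4, and C4 carries an exocyclic CH2 that ends on arene ring B. C5 can therefore be carried as the halomethyl group of an ester of the C2–C3 acid, and C4 with its exocyclic carbon as a vinyl group on C3. A 5-exo attack of the C5 radical on C4 then closes ring L and leaves a radical on exactly the carbon that must bond to ring B; the C3 stereocentre next to it sets the trans relationship.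
3. Acid 19 comes from a deconjugative Evans alkylation of N-crotonyl oxazolidinone 17 with benzylic bromide 14. Bromide 14 comes from an enantioselective dirhodium-carbenoid C–H insertion (dihydrobenzofuran ring, cis) followed by C3 epimerization to trans.
4. Aryl iodide 31 comes from an Evans syn-aldol of (aryloxy)acetyl imide 25 with aldehyde 2 (threo), then Mitsunobu inversion at the benzylic carbinol (erythro).
5. Ring order: dihydrobenzofuran (step 5), then γ-lactone (step 24). The four arenes come from vanillin, methyl 5-iodovanillate and 4-iodoguaiacol.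

Key step: step 24

Assumption: Rh2(R-PTTL)4 is taken to give the (2S,3R)-cis ester 8, the mirror image of the outcome known for the (S)-tert-leucinate catalyst with 2-benzyloxyphenyl diazoacetates; if the sense proves opposite, the enantiomeric catalyst is used without other change.

Abbreviations: TIPS = triisopropylsilyl, TBS = tert-butyldimethylsilyl, ArS = 3-methoxy-4-[(triisopropylsilyl)oxy]phenyl.

**Route**

Step 1
Reactants: 1 vanillin (4-hydroxy-3-methoxybenzaldehyde)
Product: 2 3-methoxy-4-[(triisopropylsilyl)oxy]benzaldehyde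
Conditions: TIPSCl, imidazole, DMF, rt
Reagents that add atoms: chlorotriisopropylsilane (TIPSCl), CC(C)[Si](Cl)(C(C)C)C(C)C
Why: Imidazole-promoted silylation of the phenol; the bulky aryl TIPS ether should survive the basic steps ahead and is removed by fluoride at the end.

Step 2
Reactants: 2 3-methoxy-4-[(triisopropylsilyl)oxy]benzaldehyde
Product: 3 (ArS)methanol
Conditions: NaBH4, MeOH, 0 °C
Reagents that add atoms: none
Why: Borohydride reduction of the aryl aldehyde to the benzylic alcohol, with the aryl silyl ether inert at 0 °C.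

Step 3
Reactants: 3 (ArS)methanol; 4 methyl 4-hydroxy-3-iodo-5-methoxybenzoate (methyl 5-iodovanillate)
Product: 5 methyl 3-iodo-5-methoxy-4-[(ArS)methoxy]benzoate
Conditions: PPh3, DIAD, THF, 0 °C to rt
Reagents that add atoms: none
Why: Mitsunobu etherification, in which the acidic hindered phenol displaces the oxyphosphonium of the primary benzylic alcohol and an unstable p-silyloxybenzyl halide is avoided.

Step 4
Reactants: 5 methyl 3-iodo-5-methoxy-4-[(ArS)methoxy]benzoate; 6 ethyl diazoacetate
Product: 7 methyl 3-(1-diazo-2-ethoxy-2-oxoethyl)-5-methoxy-4-[(ArS)methoxy]benzoate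
Conditions: Pd(PPh3)4 (5 mol %), Ag2CO3 (0.5 equiv), Et3N, toluene, rt
Reagents that add atoms: none
Why: Palladium-catalysed cross-coupling of an aryl iodide with the C–H bond of a diazoacetate (oxidative addition, base-assisted palladation of the diazo carbon, reductive elimination) keeps the diazo group and gives the aryl diazoacetate directly.

Step 5
Reactants: 7 aryl diazoacetate
Product: 8 3-ethyl 5-methyl (2S,3R)-7-methoxy-2-(ArS)-2,3-dihydro-1-benzofuran-3,5-dicarboxylate (2,3-cis)
Conditions: Rh2(R-PTTL)4 [dirhodium tetrakis(N-phthaloyl-(R)-tert-leucinate)] (1 mol %), toluene, −60 °C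
Reagents that add atoms: none
Why: Intramolecular 1,5 C–H insertion of the dirhodium carbenoid into the electron-rich benzylic ether C–H closes the dihydrobenzofuran; the chiral carboxylate ligands select one enantiotopic C–H (C2 set as S) and the concerted insertion gives the 2,3-cis ester kinetically.

Step 6
Reactants: 8 cis diester
Product: 9 3-ethyl 5-methyl (2S,3S)-7-methoxy-2-(ArS)-2,3-dihydro-1-benzofuran-3,5-dicarboxylate (2,3-trans)
Conditions: DBU (0.5 equiv), toluene, 60 °C
Reagents that add atoms: none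
Why: Base-mediated epimerization at C3 (benzylic and α to the ester) should lead to the thermodynamically preferred 2,3-trans isomer, setting C3, while C2 has no acidic hydrogen and the 5-endo ring-opening elimination is stereoelectronically disfavoured.

Step 7
Reactants: 9 trans diester
Product: 10 [(2S,3R)-7-methoxy-2-(ArS)-2,3-dihydro-1-benzofuran-3,5-diyl]dimethanol
Conditions: i-Bu2AlH (5 equiv), CH2Cl2, −78 to 0 °C; Rochelle salt work-up
Reagents that add atoms: none
Why: Exhaustive hydride reduction takes both esters to primary alcohols without touching the silyl ether or the cyclic benzylic ether.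

Step 8
Reactants: 10 diol
Product: 11 (2S,3R)-3-(hydroxymethyl)-7-methoxy-2-(ArS)-2,3-dihydro-1-benzofuran-5-carbaldehyde
Conditions: activated MnO2 (excess), CH2Cl2, rt
Reagents that add atoms: none
Why: MnO2 oxidizes benzylic alcohols selectively, so only the ring CH2OH becomes the aldehyde and the two primary alcohols are differentiated.

Step 9
Reactants: 11 hydroxy aldehyde
Product: 12 (2S,3R)-3-[(TBS-oxy)methyl]-7-methoxy-2-(ArS)-2,3-dihydro-1-benzofuran-5-carbaldehyde
Conditions: TBSCl, imidazole, DMF, rt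
Reagents that add atoms: tert-butylchlorodimethylsilane (TBSCl), CC(C)(C)[Si](C)(C)Cl
Why: Standard silylation of the remaining primary alcohol.

Step 10
Reactants: 12 silyl ether aldehyde
Product: 13 {(2S,3R)-3-[(TBS-oxy)methyl]-7-methoxy-2-(ArS)-2,3-dihydro-1-benzofuran-5-yl}methanol
Conditions: NaBH4, MeOH/THF, 0 °C
Reagents that add atoms: none
Why: Borohydride reduction of the aryl aldehyde, with silyl ethers untouched.

Step 11
Reactants: 13 benzylic alcohol
Product: 14 (2S,3R)-5-(bromomethyl)-3-[(TBS-oxy)methyl]-7-methoxy-2-(ArS)-2,3-dihydro-1-benzofuran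
Conditions: CBr4, PPh3, CH2Cl2, 0 °C; used at once
Reagents that add atoms: carbon tetrabromide, BrC(Br)(Br)Br
Why: Appel bromination under neutral conditions gives the reactive p-alkoxybenzylic bromide without acid that could ionize the cyclic benzylic ether.

Step 12
Reactants: 15 (4R)-4-benzyl-1,3-oxazolidin-2-one; 16 (2E)-but-2-enoyl chloride
Product: 17 (4R)-4-benzyl-3-[(2E)-but-2-enoyl]-1,3-oxazolidin-2-one
Conditions: n-BuLi, THF, −78 °C; then 16
Reagents that add atoms: none
Why: N-acylation of the lithiated oxazolidinone with the acid chloride.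

Step 13
Reactants: 17 N-crotonyl imide; 14 benzylic bromide
Product: 18 (4R)-4-benzyl-3-[(2R)-2-(Ar′-methyl)but-3-enoyl]-1,3-oxazolidin-2-one, Ar′ = the dihydrobenzofuran-5-yl unit of 14
Conditions: NaN(SiMe3)2, THF, −78 °C; then 14, −78 to −40 °C
Reagents that add atoms: none
Why: Deconjugative Evans alkylation, in which γ-deprotonation gives the chelated Z-dienolate that is alkylated at the α-carbon on the face away from the auxiliary benzyl group; this sets the R centre that becomes lactone C3 and leaves the vinyl group out of conjugation.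

Step 14
Reactants: 18 alkylated imide
Product: 19 (2R)-2-(Ar′-methyl)but-3-enoic acid
Conditions: LiOH, H2O2, THF/H2O, 0 °C; Na2SO3, then dilute HCl to pH 3
Reagents that add atoms: hydrogen peroxide (as LiOOH; supplies the acid hydroxyl oxygen), OO
Why: Lithium hydroperoxide attacks the exocyclic imide carbonyl selectively at 0 °C, releasing the acid and the auxiliary without epimerizing the α-centre or moving the double bond.

Step 15
Reactants: 19 acid; 20 chloromethyl chlorosulfate
Product: 21 chloromethyl (2R)-2-(Ar′-methyl)but-3-enoate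
Conditions: NaHCO3, Bu4NHSO4 (10 mol %), CH2Cl2/H2O, 0 °C to rt
Reagents that add atoms: none
Why: Phase-transfer O-alkylation of the carboxylate (displacement of chlorosulfate) is the standard mild route to chloromethyl esters and brings in the future lactone O–CH2 carbon.

Step 16
Reactants: 15 (4R)-4-benzyl-1,3-oxazolidin-2-one; 22 bromoacetyl bromide
Product: 23 (4R)-4-benzyl-3-(bromoacetyl)-1,3-oxazolidin-2-one
Conditions: n-BuLi, THF, −78 °C; then 22
Reagents that add atoms: none
Why: N-acylation of the lithiated oxazolidinone at low temperature, where the acyl bromide reacts faster than the alkyl bromide.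

Step 17
Reactants: 23 bromoacetyl imide; 24 4-iodo-2-methoxyphenol
Product: 25 (4R)-4-benzyl-3-[(4-iodo-2-methoxyphenoxy)acetyl]-1,3-oxazolidin-2-one
Conditions: K2CO3, acetone, rt
Reagents that add atoms: none
Why: Williamson displacement of the activated α-bromo imide by the phenoxide.

Step 18
Reactants: 25 (aryloxy)acetyl imide; 2 3-methoxy-4-[(triisopropylsilyl)oxy]benzaldehyde
Product: 26 (4R)-4-benzyl-3-[(2R,3S)-3-hydroxy-2-(4-iodo-2-methoxyphenoxy)-3-(ArS)propanoyl]-1,3-oxazolidin-2-one
Conditions: Bu2BOTf, i-Pr2NEt, CH2Cl2, −78 to 0 °C; then 2, −78 to 0 °C; pH 7 buffer, MeOH, H2O2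
Reagents that add atoms: none
Why: Evans syn-aldol, in which the Z-boron enolate reacts through a closed chair transition state on the face away from the auxiliary benzyl group, setting both centres (2,3-syn, the threo series).

Step 19
Reactants: 26 aldol adduct
Product: 27 (1S,2S)-2-(4-iodo-2-methoxyphenoxy)-1-(ArS)propane-1,3-diol (threo)
Conditions: LiBH4, THF, MeOH (1 equiv), 0 °C
Reagents that add atoms: none
Why: Reductive removal of the auxiliary to the primary alcohol, with aryl iodide and silyl ether unaffected.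

Step 20
Reactants: 27 threo diol
Product: 28 (1S,2S)-3-(TBS-oxy)-2-(4-iodo-2-methoxyphenoxy)-1-(ArS)propan-1-ol
Conditions: TBSCl (1.05 equiv), imidazole, CH2Cl2, 0 °C
Reagents that add atoms: tert-butylchlorodimethylsilane (TBSCl), CC(C)(C)[Si](C)(C)Cl
Why: The primary hydroxyl is silylated much faster than the hindered secondary benzylic one.

Step 21
Reactants: 28 threo alcohol
Product: 29 (1R,2S)-3-(TBS-oxy)-2-(4-iodo-2-methoxyphenoxy)-1-(ArS)propyl 4-nitrobenzoate
Conditions: 4-nitrobenzoic acid, PPh3, DIAD, toluene, −20 °C to rt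
Reagents that add atoms: 4-nitrobenzoic acid, OC(=O)c1ccc(cc1)[N+](=O)[O-]
Why: Mitsunobu esterification with inversion at the benzylic carbinol converts the threo into the erythro series and sets the 1R centre.

Step 22
Reactants: 29 4-nitrobenzoate
Product: 30 (1R,2S)-3-(TBS-oxy)-2-(4-iodo-2-methoxyphenoxy)-1-(ArS)propan-1-ol (erythro)
Conditions: K2CO3 (0.5 equiv), MeOH/THF, 0 °C
Reagents that add atoms: none
Why: Mild methanolysis of the activated aryl ester, short and cold enough that the aryl TIPS ether should be retained.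

Step 23
Reactants: 30 erythro alcohol
Product: 31 (1R,2S)-1,3-bis(TBS-oxy)-2-(4-iodo-2-methoxyphenoxy)-1-(ArS)propane
Conditions: TBSOTf, 2,6-lutidine, CH2Cl2, −78 to 0 °C
Reagents that add atoms: tert-butyldimethylsilyl trifluoromethanesulfonate (TBSOTf), CC(C)(C)[Si](C)(C)OS(=O)(=O)C(F)(F)F
Why: Silyl triflate with a hindered base silylates the hindered secondary benzylic alcohol without ionizing it.

Step 24
Reactants: 21 chloromethyl ester; 31 aryl iodide
Product: 33 pentasilylated (3R,4R)-lactone (TBS3/TIPS2 ether of the target), via iodomethyl ester 32 (not isolated)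
Conditions: 21, NaI (2 equiv), DMA, rt, 30 min, dark; this solution added over 8 h to 31, NiBr2(dme) (10 mol %), 4,4′-di-tert-butyl-2,2′-bipyridine (12 mol %), Mn powder (3 equiv), DMA (0.02 M), 40 °C
Reagents that add atoms: none
Why: Proposed new method: halogen-atom abstraction from iodomethyl ester 32 by a low-valent nickel–bipyridine species gives the acyloxymethyl radical on the future lactone O–CH2 carbon, which adds 5-exo-trig to the internal vinyl carbon and so closes the γ-lactone by the bond between the O–CH2 carbon and the β-carbon; the primary radical left on the exocyclic CH2 is captured by the aryl–nickel species formed by oxidative addition of 31 to zerovalent nickel, reductive elimination from the trivalent nickel intermediate makes the CH2–aryl bond, and Mn returns nickel to the zerovalent state. The closest known reaction types are the nickel-catalysed tandem 5-exo radical cyclization/aryl cross-coupling of alkene-tethered haloacetals and alkyl halides used for β-benzyl-γ-butyrolactone lignans, and the tin-hydride lactonization of alkenoyloxymethyl radicals from halomethyl but-3-enoates; new here is their union with an acyloxymethyl iodide as radical precursor. The one ring closed is the lactone, by 5-exo-trig radical addition. The new stereocentre (lactone C4, R) is controlled by the adjacent C3 centre: in the chair-like 5-exo transition state the large arylmethyl group on C3 sits pseudo-equatorial, so the new exocyclic bond should form trans to it, and any cis isomer must be removed by chromatography because it cannot be corrected by epimerization. The step needs ring closure to outrun capture of the open radical by aryl–nickel, and it needs aryl–alkyl cross-selectivity; the first is addressed by low nickel concentration, dilution, slow addition of 32 and 40 °C (the radical must reach the s-cis ester rotamer before it can close), the second by the different activation modes of the two iodides (two-electron oxidative addition for the aryl iodide, halogen abstraction for the activated α-oxy alkyl iodide).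

Step 25
Reactants: 33 pentasilylated lactone
Product: 34 target, (3R,4R)-4-[(4-{[(1R,2S)-1,3-dihydroxy-1-(4-hydroxy-3-methoxyphenyl)propan-2-yl]oxy}-3-methoxyphenyl)methyl]-3-{[(2S,3R)-2-(4-hydroxy-3-methoxyphenyl)-3-(hydroxymethyl)-7-methoxy-2,3-dihydro-1-benzofuran-5-yl]methyl}oxolan-2-one
Conditions: Bu4NF (8 equiv), AcOH (8 equiv), THF, 0 °C to rt
Reagents that add atoms: none
Why: Fluoride cleaves the two aryl TIPS and three alkyl TBS ethers, and the acetic acid buffer keeps the phenols protonated so that the lactone, the benzylic alcohol and the cyclic benzylic ether should be left intact.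

**Compound list**

1 | vanillin (4-hydroxy-3-methoxybenzaldehyde) | COc1cc(C=O)ccc1O | starting material
2 | 3-methoxy-4-[(triisopropylsilyl)oxy]benzaldehyde | COc1cc(C=O)ccc1O[Si](C(C)C)(C(C)C)C(C)C | intermediate
3 | {3-methoxy-4-[(triisopropylsilyl)oxy]phenyl}methanol | COc1cc(CO)ccc1O[Si](C(C)C)(C(C)C)C(C)C | intermediate
4 | methyl 4-hydroxy-3-iodo-5-methoxybenzoate | COC(=O)c1cc(I)c(O)c(OC)c1 | starting material
5 | methyl 3-iodo-5-methoxy-4-[(ArS)methoxy]benzoate | COC(=O)c1cc(I)c(OCc2ccc(O[Si](C(C)C)(C(C)C)C(C)C)c(OC)c2)c(OC)c1 | intermediate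
6 | ethyl diazoacetate | CCOC(=O)C=[N+]=[N-] | starting material
7 | methyl 3-(1-diazo-2-ethoxy-2-oxoethyl)-5-methoxy-4-[(ArS)methoxy]benzoate | CCOC(=O)C(=[N+]=[N-])c1cc(C(=O)OC)cc(OC)c1OCc1ccc(O[Si](C(C)C)(C(C)C)C(C)C)c(OC)c1 | intermediate
8 | 3-ethyl 5-methyl (2S,3R)-7-methoxy-2-(ArS)-2,3-dihydro-1-benzofuran-3,5-dicarboxylate (cis) | COC(=O)c1cc(OC)c2c(c1)[C@@H](C(=O)OCC)[C@@H](c1ccc(O[Si](C(C)C)(C(C)C)C(C)C)c(OC)c1)O2 | intermediate
9 | 3-ethyl 5-methyl (2S,3S)-7-methoxy-2-(ArS)-2,3-dihydro-1-benzofuran-3,5-dicarboxylate (trans) | COC(=O)c1cc(OC)c2c(c1)[C@H](C(=O)OCC)[C@@H](c1ccc(O[Si](C(C)C)(C(C)C)C(C)C)c(OC)c1)O2 | intermediate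
10 | [(2S,3R)-7-methoxy-2-(ArS)-2,3-dihydro-1-benzofuran-3,5-diyl]dimethanol | OCc1cc(OC)c2c(c1)[C@H](CO)[C@@H](c1ccc(O[Si](C(C)C)(C(C)C)C(C)C)c(OC)c1)O2 | intermediate
11 | (2S,3R)-3-(hydroxymethyl)-7-methoxy-2-(ArS)-2,3-dihydro-1-benzofuran-5-carbaldehyde | O=Cc1cc(OC)c2c(c1)[C@H](CO)[C@@H](c1ccc(O[Si](C(C)C)(C(C)C)C(C)C)c(OC)c1)O2 | intermediate
12 | (2S,3R)-3-{[(tert-butyldimethylsilyl)oxy]methyl}-7-methoxy-2-(ArS)-2,3-dihydro-1-benzofuran-5-carbaldehyde | O=Cc1cc(OC)c2c(c1)[C@H](CO[Si](C)(C)C(C)(C)C)[C@@H](c1ccc(O[Si](C(C)C)(C(C)C)C(C)C)c(OC)c1)O2 | intermediate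
13 | [(2S,3R)-3-{[(tert-butyldimethylsilyl)oxy]methyl}-7-methoxy-2-(ArS)-2,3-dihydro-1-benzofuran-5-yl]methanol | OCc1cc(OC)c2c(c1)[C@H](CO[Si](C)(C)C(C)(C)C)[C@@H](c1ccc(O[Si](C(C)C)(C(C)C)C(C)C)c(OC)c1)O2 | intermediate
14 | tert-butyl{[(2S,3R)-5-(bromomethyl)-7-methoxy-2-(ArS)-2,3-dihydro-1-benzofuran-3-yl]methoxy}dimethylsilane | BrCc1cc(OC)c2c(c1)[C@H](CO[Si](C)(C)C(C)(C)C)[C@@H](c1ccc(O[Si](C(C)C)(C(C)C)C(C)C)c(OC)c1)O2 | intermediate
15 | (4R)-4-benzyl-1,3-oxazolidin-2-one | O=C1OC[C@@H](Cc2ccccc2)N1 | starting material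
16 | (2E)-but-2-enoyl chloride | C/C=C/C(Cl)=O | starting material
17 | (4R)-4-benzyl-3-[(2E)-but-2-enoyl]-1,3-oxazolidin-2-one | C/C=C/C(=O)N1[C@H](Cc2ccccc2)COC1=O | intermediate
18 | (4R)-4-benzyl-3-[(2R)-2-({(2S,3R)-3-{[(tert-butyldimethylsilyl)oxy]methyl}-7-methoxy-2-(ArS)-2,3-dihydro-1-benzofuran-5-yl}methyl)but-3-enoyl]-1,3-oxazolidin-2-one | O=C1OC[C@@H](Cc2ccccc2)N1C(=O)[C@@H](C=C)Cc1cc(OC)c2c(c1)[C@H](CO[Si](C)(C)C(C)(C)C)[C@@H](c1ccc(O[Si](C(C)C)(C(C)C)C(C)C)c(OC)c1)O2 | intermediate
19 | (2R)-2-({(2S,3R)-3-{[(tert-butyldimethylsilyl)oxy]methyl}-7-methoxy-2-(ArS)-2,3-dihydro-1-benzofuran-5-yl}methyl)but-3-enoic acid | OC(=O)[C@@H](C=C)Cc1cc(OC)c2c(c1)[C@H](CO[Si](C)(C)C(C)(C)C)[C@@H](c1ccc(O[Si](C(C)C)(C(C)C)C(C)C)c(OC)c1)O2 | intermediate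
20 | chloromethyl chlorosulfate | ClCOS(=O)(=O)Cl | starting material
21 | chloromethyl (2R)-2-({(2S,3R)-3-{[(tert-butyldimethylsilyl)oxy]methyl}-7-methoxy-2-(ArS)-2,3-dihydro-1-benzofuran-5-yl}methyl)but-3-enoate | ClCOC(=O)[C@@H](C=C)Cc1cc(OC)c2c(c1)[C@H](CO[Si](C)(C)C(C)(C)C)[C@@H](c1ccc(O[Si](C(C)C)(C(C)C)C(C)C)c(OC)c1)O2 | intermediate
22 | bromoacetyl bromide | BrCC(Br)=O | starting material
23 | (4R)-4-benzyl-3-(bromoacetyl)-1,3-oxazolidin-2-one | O=C1OC[C@@H](Cc2ccccc2)N1C(=O)CBr | intermediate
24 | 4-iodo-2-methoxyphenol | COc1cc(I)ccc1O | starting material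
25 | (4R)-4-benzyl-3-[(4-iodo-2-methoxyphenoxy)acetyl]-1,3-oxazolidin-2-one | O=C1OC[C@@H](Cc2ccccc2)N1C(=O)COc1ccc(I)cc1OC | intermediate
26 | (4R)-4-benzyl-3-[(2R,3S)-3-hydroxy-2-(4-iodo-2-methoxyphenoxy)-3-(ArS)propanoyl]-1,3-oxazolidin-2-one | COc1cc([C@H](O)[C@H](C(=O)N2[C@H](Cc3ccccc3)COC2=O)Oc2ccc(I)cc2OC)ccc1O[Si](C(C)C)(C(C)C)C(C)C | intermediate
27 | (1S,2S)-2-(4-iodo-2-methoxyphenoxy)-1-(ArS)propane-1,3-diol | COc1cc([C@H](O)[C@H](CO)Oc2ccc(I)cc2OC)ccc1O[Si](C(C)C)(C(C)C)C(C)C | intermediate
28 | (1S,2S)-3-[(tert-butyldimethylsilyl)oxy]-2-(4-iodo-2-methoxyphenoxy)-1-(ArS)propan-1-ol | COc1cc([C@H](O)[C@H](CO[Si](C)(C)C(C)(C)C)Oc2ccc(I)cc2OC)ccc1O[Si](C(C)C)(C(C)C)C(C)C | intermediate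
29 | (1R,2S)-3-[(tert-butyldimethylsilyl)oxy]-2-(4-iodo-2-methoxyphenoxy)-1-(ArS)propyl 4-nitrobenzoate | COc1cc([C@@H](OC(=O)c2ccc(cc2)[N+](=O)[O-])[C@H](CO[Si](C)(C)C(C)(C)C)Oc2ccc(I)cc2OC)ccc1O[Si](C(C)C)(C(C)C)C(C)C | intermediate
30 | (1R,2S)-3-[(tert-butyldimethylsilyl)oxy]-2-(4-iodo-2-methoxyphenoxy)-1-(ArS)propan-1-ol | COc1cc([C@@H](O)[C@H](CO[Si](C)(C)C(C)(C)C)Oc2ccc(I)cc2OC)ccc1O[Si](C(C)C)(C(C)C)C(C)C | intermediate
31 | {4-[(1R,2S)-1,3-bis{[tert-butyl(dimethyl)silyl]oxy}-2-(4-iodo-2-methoxyphenoxy)propyl]-2-methoxyphenoxy}tri(propan-2-yl)silane | COc1cc([C@@H](O[Si](C)(C)C(C)(C)C)[C@H](CO[Si](C)(C)C(C)(C)C)Oc2ccc(I)cc2OC)ccc1O[Si](C(C)C)(C(C)C)C(C)C | intermediate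
32 | iodomethyl (2R)-2-({(2S,3R)-3-{[(tert-butyldimethylsilyl)oxy]methyl}-7-methoxy-2-(ArS)-2,3-dihydro-1-benzofuran-5-yl}methyl)but-3-enoate | ICOC(=O)[C@@H](C=C)Cc1cc(OC)c2c(c1)[C@H](CO[Si](C)(C)C(C)(C)C)[C@@H](c1ccc(O[Si](C(C)C)(C(C)C)C(C)C)c(OC)c1)O2 | intermediate (formed in the flask in step 24, not isolated)
33 | (3R,4R)-4-[(4-{[(1R,2S)-1,3-bis(TBS-oxy)-1-(ArS)propan-2-yl]oxy}-3-methoxyphenyl)methyl]-3-({(2S,3R)-3-[(TBS-oxy)methyl]-7-methoxy-2-(ArS)-2,3-dihydro-1-benzofuran-5-yl}methyl)oxolan-2-one | COc1cc([C@@H](O[Si](C)(C)C(C)(C)C)[C@H](CO[Si](C)(C)C(C)(C)C)Oc2ccc(C[C@H]3COC(=O)[C@@H]3Cc3cc(OC)c4c(c3)[C@H](CO[Si](C)(C)C(C)(C)C)[C@@H](c3ccc(O[Si](C(C)C)(C(C)C)C(C)C)c(OC)c3)O4)cc2OC)ccc1O[Si](C(C)C)(C(C)C)C(C)C | intermediate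
34 | (3R,4R)-4-[(4-{[(1R,2S)-1,3-dihydroxy-1-(4-hydroxy-3-methoxyphenyl)propan-2-yl]oxy}-3-methoxyphenyl)methyl]-3-{[(2S,3R)-2-(4-hydroxy-3-methoxyphenyl)-3-(hydroxymethyl)-7-methoxy-2,3-dihydro-1-benzofuran-5-yl]methyl}oxolan-2-one | COc1cc([C@@H](O)[C@H](CO)Oc2ccc(C[C@H]3COC(=O)[C@@H]3Cc3cc(OC)c4c(c3)[C@H](CO)[C@@H](c3ccc(O)c(OC)c3)O4)cc2OC)ccc1O | target

**Step count and risks**

Total steps: 25. Longest linear sequence: 16 steps (1–11, 13–15, 24, 25).

Steps most likely to fail:

1. Step 24 (proposed new method). The acyloxymethyl radical may be intercepted by the aryl–nickel species, or reduced, before the ester has rotated into the s-cis rotamer needed for 5-exo closure; this would give open-chain aryl-transfer or reduction products, and the trans/cis control at the new centre may also be insufficient. The fallback uses known chemistry, sets out from 21 and 31 and comes back at 33. Finkelstein exchange of 21 (NaI, acetone) gives iodomethyl ester 32, isolated this time. Iodine-atom-transfer radical cyclization (Bu6Sn2 10 mol %, visible light, benzene, 80 °C, 0.02 M) should then give the iodomethyl lactone F1; the open radical has no fast competing exit and the chain is carried by iodine transfer from 32 to the cyclized primary radical. This still closes the lactone by the same bond between the O–CH2 carbon and the β-carbon, trans to the C3 substituent. F1 is then joined to 31 in a separate nickel-catalysed cross-electrophile coupling of a primary alkyl iodide with an aryl iodide (NiI2, 4,4′-di-tert-butyl-2,2′-bipyridine, Zn, DMA, rt) to return to 33.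

2. Step 21. The electron-rich benzylic oxyphosphonium may ionize, so that inversion is accompanied by partial retention or by elimination. The fallback sets out from 28 and comes back at 30. Oxidation with Dess–Martin periodinane (NaHCO3, CH2Cl2) gives the aryl ketone F2. Chelation-controlled reduction with Zn(BH4)2 (Et2O, −40 °C) then delivers hydride to the zinc chelate of the carbonyl and the α-aryloxy oxygen from the face opposite the CH2OTBS group, which should give the anti (erythro) alcohol 30.

3. Step 4. The diazo ester may decompose (carbene dimerization, azine formation) faster than it couples at the ortho-alkoxy-substituted aryl iodide. The fallback sets out from 5 and comes back at 7. Negishi coupling of 5 with the Reformatsky reagent BrZnCH2CO2Et (Pd2(dba)3, XPhos, THF, 60 °C) gives the arylacetate F3, and Regitz diazo transfer (4-acetamidobenzenesulfonyl azide, DBU, MeCN) converts F3 into 7.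

**Further compounds**

F1 | step 24 | (3R,4R)-3-({(2S,3R)-3-{[(tert-butyldimethylsilyl)oxy]methyl}-7-methoxy-2-(ArS)-2,3-dihydro-1-benzofuran-5-yl}methyl)-4-(iodomethyl)oxolan-2-one | IC[C@H]1COC(=O)[C@@H]1Cc1cc(OC)c2c(c1)[C@H](CO[Si](C)(C)C(C)(C)C)[C@@H](c1ccc(O[Si](C(C)C)(C(C)C)C(C)C)c(OC)c1)O2
F2 | step 21 | (2S)-3-[(tert-butyldimethylsilyl)oxy]-2-(4-iodo-2-methoxyphenoxy)-1-(ArS)propan-1-one | COc1cc(C(=O)[C@H](CO[Si](C)(C)C(C)(C)C)Oc2ccc(I)cc2OC)ccc1O[Si](C(C)C)(C(C)C)C(C)C
F3 | step 4 | methyl 3-(2-ethoxy-2-oxoethyl)-5-methoxy-4-[(ArS)methoxy]benzoate | CCOC(=O)Cc1cc(C(=O)OC)cc(OC)c1OCc1ccc(O[Si](C(C)C)(C(C)C)C(C)C)c(OC)c1
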